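The route rests on cutting C4–C5 and C9–C10 of the trans-decalin together. In ring A the oxygenated C2 and the gem-dimethyl carbon C4 are 1,3-related, so they can be the two C–O termini of a 2,2-dimethyloxetane. The C8=C17 exocyclic methylene of ring B is what an allylsilane leaves behind. One Lewis-acid-triggered cationic cascade ionizes the oxetane at C4, closes ring A and then ring B, sets C5, C10 and C9 from the lone C2 stereocentre and keeps the oxygen on C2. Its precursor is an acyclic oxetanyl triene ester bearing CH2SiMe3 on C8, joined at C5–C6 by Negishi coupling. Oxidation and hydride reduction finally make C2–O axial.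

Key step: step 14

Remark on the chemistry: atoms carry labdane numbers (ring A = C1–C5 and C10, ring B = C5–C10, chain C11–C16, C17 = exocyclic CH2, C18/C19 on C4, C20 on C10). In these terms the target is (13E)-2β-acetoxylabda-8(17),13-dien-15-oic acid, 2R,5S,9S,10S, with the acetoxy group axial on ring A.

Step 1
Reactants: 1 trimethylsilylacetylene; 2 (S)-epichlorohydrin
Product: 4 (S)-1-chloro-5-(trimethylsilyl)pent-4-yn-2-ol, via lithium (trimethylsilyl)acetylide 3 (not isolated)
Conditions: 1, n-BuLi, THF, −78 °C; BF3·OEt2; then 2, −78 °C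
Reagents that add atoms: none
Why: BF3-assisted opening of a terminal epoxide by a lithium acetylide (Yamaguchi–Hirao alkynylation) occurs at the unsubstituted ring carbon faster than chloride displacement, so the C–O bond of the stereocentre (future C2) is untouched and its configuration is kept.

Step 2
Reactants: 4 (S)-1-chloro-5-(trimethylsilyl)pent-4-yn-2-ol
Product: 5 (S)-trimethyl[3-(oxiran-2-yl)prop-1-yn-1-yl]silane
Conditions: NaH, THF, 0 °C
Reagents that add atoms: none
Why: Intramolecular Williamson closure (3-exo-tet) of the chlorohydrin alkoxide moves the epoxide to the former CH2Cl end without touching the stereocentre, and an aprotic hydride base is used because hydroxide or methoxide would also cleave the alkynyl C–Si bond.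

Step 3
Reactants: 5 (S)-trimethyl[3-(oxiran-2-yl)prop-1-yn-1-yl]silane; 6 isopropenylmagnesium bromide
Product: 7 (R)-2-methyl-7-(trimethylsilyl)hept-1-en-6-yn-4-ol
Conditions: CuI (10 mol %), THF, −40 to −10 °C
Reagents that add atoms: none
Why: Copper-catalysed Grignard opening of a monosubstituted epoxide is an SN2 attack at the CH2 terminus that brings in C4, C18 and C19 and leaves the carbinol centre unchanged in space (S becomes R only through the CIP ranking).

Step 4
Reactants: 7 (R)-2-methyl-7-(trimethylsilyl)hept-1-en-6-yn-4-ol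
Product: 9 (S)-2-methylhept-6-yne-2,4-diol, via silyl alkynyl diol 8 (not isolated)
Conditions: Co(acac)2 (20 mol %), PhSiH3, O2 (1 atm), THF, rt; then K2CO3, MeOH, rt
Reagents that add atoms: dioxygen O=O
Why: Mukaiyama hydration (cobalt hydride hydrogen-atom transfer, O2 capture of the tertiary radical, silane reduction) is Markovnikov-selective for the 1,1-disubstituted alkene while the alkyne is still silyl-capped, and the methanolic carbonate then frees any O-silylated product and protiodesilylates the alkyne without touching C2 (R becomes S only through the CIP ranking).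

Step 5
Reactants: 9 (S)-2-methylhept-6-yne-2,4-diol
Product: 11 (4S,6E)-7-iodo-2,6-dimethylhept-6-ene-2,4-diol, via alkenyldimethylalane 10 (not isolated)
Conditions: Me3Al (5 equiv), Cp2ZrCl2 (0.3 equiv), CH2Cl2, 0 °C to rt; then I2, THF, −30 °C
Reagents that add atoms: trimethylaluminium C[Al](C)C; iodine II
Why: Zirconium-catalysed methylalumination (Negishi carboalumination) adds methyl (C20) and aluminium syn with aluminium on the terminal carbon, tolerates both hydroxyls as aluminium alkoxides when excess Me3Al is present, and iodinolysis with retention should give the (E)-iodide.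

Step 6
Reactants: 11 (4S,6E)-7-iodo-2,6-dimethylhept-6-ene-2,4-diol
Product: 12 (4S,6E)-2-hydroxy-7-iodo-2,6-dimethylhept-6-en-4-yl methanesulfonate
Conditions: MsCl (1.05 equiv), Et3N, CH2Cl2, −30 °C
Reagents that add atoms: methanesulfonyl chloride CS(=O)(=O)Cl
Why: Sulfonylation with one equivalent of reagent at low temperature distinguishes the secondary from the hindered tertiary hydroxyl and does not break the C2–O bond.

Step 7
Reactants: 12 (4S,6E)-2-hydroxy-7-iodo-2,6-dimethylhept-6-en-4-yl methanesulfonate
Product: 13 (4R)-4-[(2E)-3-iodo-2-methylprop-2-en-1-yl]-2,2-dimethyloxetane (fragment 1)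
Conditions: NaH, THF, 0 to 40 °C
Reagents that add atoms: none
Why: Intramolecular Williamson etherification (4-exo-tet), helped by the gem-dimethyl effect, lets the tertiary alkoxide displace the secondary mesylate by SN2 with inversion, which turns (S)-C2 into the (R)-oxetane carbon that the cascade needs.

Step 8
Reactants: 14 (trimethylsilyl)methylmagnesium chloride; 15 tert-butyl(but-3-yn-1-yloxy)dimethylsilane; 16 ethylene oxide
Product: 19 (Z)-6-(tert-butyldimethylsilyloxy)-4-[(trimethylsilyl)methyl]hex-3-en-1-ol, via (trimethylsilyl)methylcopper 17 (not isolated), via alkenylcopper 18 (not isolated)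
Conditions: 14, CuBr·SMe2, Et2O/Me2S, −40 °C; 15, −20 to 0 °C; LiC≡C(CH2)3CH3 (from 1-hexyne, n-BuLi), HMPA, −78 °C; 16, −78 to 0 °C
Reagents that add atoms: none
Why: Syn carbocupration of a terminal alkyne puts the silylmethyl group on the internal carbon and copper on the terminal one on the same side, the β-hydrogen-free copper reagent tolerates the warming that its slow transfer needs, and the alkenylcopper, converted into a mixed alkynyl cuprate, opens ethylene oxide with retention so that C17 and C11 end up cis (Z by the CIP rules because CH2Si outranks CH2C, while the chain carbons C7 and C11 are trans).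

Step 9
Reactants: 19 (Z)-6-(tert-butyldimethylsilyloxy)-4-[(trimethylsilyl)methyl]hex-3-en-1-ol
Product: 20 (Z)-tert-butyl({6-iodo-3-[(trimethylsilyl)methyl]hex-3-en-1-yl}oxy)dimethylsilane
Conditions: PPh3, imidazole, I2 (premixed), CH2Cl2, 0 °C
Reagents that add atoms: iodine II
Why: Appel-type iodination with the preformed phosphonium iodide converts the primary alcohol under nearly neutral conditions that leave no free iodine to attack the allylsilane and spare the silyl ether.

Step 10
Reactants: 20 (Z)-tert-butyl({6-iodo-3-[(trimethylsilyl)methyl]hex-3-en-1-yl}oxy)dimethylsilane; 21 methyl but-2-ynoate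
Product: 25 methyl (2E,6Z)-9-(tert-butyldimethylsilyloxy)-3-methyl-7-[(trimethylsilyl)methyl]nona-2,6-dienoate, via Grignard reagent 22 (not isolated), via alkylcopper 23 (not isolated), via alkenylcopper adduct 24 (not isolated)
Conditions: Mg, Et2O, rt; CuBr·SMe2, THF/Me2S, −45 °C; 21, −78 °C; MeOH, −78 °C
Reagents that add atoms: none
Why: Conjugate syn carbocupration of a 2-alkynoate by a monoalkylcopper reagent, run and protonated at −78 °C so that the adduct cannot isomerize through its allenolate, places C12 and the new H-14 cis and should thus give the (13E)-enoate.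

Step 11
Reactants: 25 methyl (2E,6Z)-9-(tert-butyldimethylsilyloxy)-3-methyl-7-[(trimethylsilyl)methyl]nona-2,6-dienoate
Product: 26 methyl (2E,6Z)-9-hydroxy-3-methyl-7-[(trimethylsilyl)methyl]nona-2,6-dienoate
Conditions: Bu4NF, AcOH (1:1), THF, 0 °C to rt
Reagents that add atoms: none
Why: Buffered fluoride cleaves the primary O–Si bond much faster than it attacks the tetraalkyl allylsilane, and the acetic acid keeps the medium from isomerizing the enoate.

Step 12
Reactants: 26 methyl (2E,6Z)-9-hydroxy-3-methyl-7-[(trimethylsilyl)methyl]nona-2,6-dienoate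
Product: 27 methyl (2E,6Z)-9-iodo-3-methyl-7-[(trimethylsilyl)methyl]nona-2,6-dienoate (fragment 2)
Conditions: PPh3, imidazole, I2 (premixed), CH2Cl2, 0 °C
Reagents that add atoms: iodine II
Why: The same Appel-type iodination gives the primary iodide without affecting the enoate, the allylsilane or either alkene geometry.

Step 13
Reactants: 27 methyl (2E,6Z)-9-iodo-3-methyl-7-[(trimethylsilyl)methyl]nona-2,6-dienoate; 13 (4R)-4-[(2E)-3-iodo-2-methylprop-2-en-1-yl]-2,2-dimethyloxetane
Product: 29 methyl (2E,6Z,10E)-12-[(2R)-4,4-dimethyloxetan-2-yl]-3,11-dimethyl-7-[(trimethylsilyl)methyl]dodeca-2,6,10-trienoate, via alkylzinc iodide 28 (not isolated)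
Conditions: 27, Zn dust, LiCl, THF, 30 °C; then 13, Pd(PPh3)4 (5 mol %), THF, rt
Reagents that add atoms: none
Why: LiCl-assisted zinc insertion into a primary iodide tolerates ester and allylsilane, and the Negishi coupling of a homoallylic alkylzinc with an alkenyl iodide under zerovalent palladium (the classical 1,5-diene synthesis) forms C5–C6 with retention of the E geometry in a donor solvent that tames the zinc salts toward the oxetane.

Step 14
Reactants: 29 methyl (2E,6Z,10E)-12-[(2R)-4,4-dimethyloxetan-2-yl]-3,11-dimethyl-7-[(trimethylsilyl)methyl]dodeca-2,6,10-trienoate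
Product: 31 methyl (13E)-2α-hydroxylabda-8(17),13-dien-15-oate (equatorial alcohol; 2S,5S,9S,10S), via trimethylsilyl ether 30 (not isolated)
Conditions: Me3SiOTf (0.3 equiv), 2,6-di-tert-butyl-4-methylpyridine (0.5 equiv), CH2Cl2 (0.005 M), −78 to −40 °C; Et3N; then K2CO3, MeOH, 0 °C
Reagents that add atoms: none
Why: Proposed new method: Me3SiOTf silylates the oxetane oxygen and the strained silyloxonium ion ionizes at its tertiary carbon C4; since C5 and the departing oxygen are tied into one six-atom loop, rear-side displacement is geometrically excluded (endocyclic restriction), so a discrete C4 cation must form, and a silyl triflate is chosen because it leaves a neutral, non-basic C2–OSiMe3 group that neither strips a proton from a C4 methyl nor drives retro-Prins (Grob-type) cleavage of C2–C3 as a metal alkoxide would. C5 of the (E)-C5=C10 alkene captures C4 (ring A, 6-endo-trig, chair), C9 of the allylsilane captures the tertiary C10 cation (ring B, 6-endo-trig, second chair), and the C8 cation, β to silicon, loses Me3Si+ to triflate, which gives only the C8=C17 exocyclic methylene and regenerates the promoter. The closest known reaction types are the epoxide-initiated, allylsilane-terminated bicyclization of polyenes and the Lewis-acid opening of 2,2-disubstituted oxetanes by tethered π-nucleophiles. C5 and C10 result from anti addition across the E alkene (trans fusion, H-5 α, C20 β), and C9 from the C8=C9 geometry with C7 trans to C11, which places the C11 chain equatorial. The step needs facial selectivity relative to C2, secured by the chair in which C2–OSiMe3 is equatorial, because the axial alternative would be syn-axial to C20 and to one C4 methyl; the (R)-oxetane carbon, unchanged in space, should therefore relay to 5S,9S,10S. The enoate is too electron-poor to take part, the hindered pyridine removes traces of TfOH that would protodesilylate the terminator, high dilution disfavours oxetane oligomerization, and any C2-axial diastereomer must be removed at this alcohol stage because oxidation would turn it into the enantiomer of the derived ketone.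

Step 15
Reactants: 31 methyl (13E)-2α-hydroxylabda-8(17),13-dien-15-oate
Product: 32 methyl (13E)-2-oxolabda-8(17),13-dien-15-oate (5S,9S,10S)
Conditions: Dess–Martin periodinane, NaHCO3, CH2Cl2, 0 °C to rt
Reagents that add atoms: none
Why: Dess–Martin oxidation under bicarbonate buffer converts the secondary alcohol into the ketone without touching the alkenes, and no stereocentre is α to the new carbonyl because C1 and C3 are CH2 groups.

Step 16
Reactants: 32 methyl (13E)-2-oxolabda-8(17),13-dien-15-oate
Product: 33 methyl (13E)-2β-hydroxylabda-8(17),13-dien-15-oate (axial alcohol; 2R,5S,9S,10S)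
Conditions: LiBH(s-Bu)3 (1.2 equiv), THF, −78 °C; then H2O2, aq NaOH, 0 °C
Reagents that add atoms: none
Why: In this substrate-controlled ketone reduction the β face of C2 is screened by the two syn-axial methyls (C20 and the axial C4 methyl), so the bulky borohydride should attack along the equatorial trajectory from the α face and give the axial 2β-alcohol, while the β,β-disubstituted enoate is not reduced at −78 °C.

Step 17
Reactants: 33 methyl (13E)-2β-hydroxylabda-8(17),13-dien-15-oate
Product: 34 (13E)-2β-hydroxylabda-8(17),13-dien-15-oic acid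
Conditions: LiOH, THF/MeOH/H2O, 50 °C; then 1 M HCl to pH 4, 0 °C
Reagents that add atoms: lithium hydroxide [Li+].[OH-]
Why: Saponification of the methyl enoate is placed before the acetylation because it could not be done selectively afterwards, and hydroxide changes neither the 13E geometry nor any stereocentre.

Step 18
Reactants: 34 (13E)-2β-hydroxylabda-8(17),13-dien-15-oic acid
Product: 36 (13E)-2β-acetoxylabda-8(17),13-dien-15-oic acid (CNP0255148.2), via mixed anhydride 35 (not isolated)
Conditions: Ac2O, DMAP, pyridine, 40 °C; then H2O, THF, rt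
Reagents that add atoms: acetic anhydride CC(=O)OC(C)=O
Why: DMAP-catalysed acylation (Steglich-type nucleophilic catalysis) is needed because the axial alcohol is flanked by two syn-axial methyls, the carboxyl group is acetylated only transiently as a mixed anhydride that water cleaves again at the acetyl carbonyl, and C2–O is not broken so 2R is kept.

Compound list
1 | trimethylsilylacetylene | C#C[Si](C)(C)C | starting material
2 | (S)-epichlorohydrin | ClC[C@@H]1CO1 | starting material
3 | lithium (trimethylsilyl)acetylide | [Li]C#C[Si](C)(C)C | intermediate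
4 | (S)-1-chloro-5-(trimethylsilyl)pent-4-yn-2-ol | ClC[C@@H](O)CC#C[Si](C)(C)C | intermediate
5 | (S)-trimethyl[3-(oxiran-2-yl)prop-1-yn-1-yl]silane | C[Si](C)(C)C#CC[C@H]1CO1 | intermediate
6 | isopropenylmagnesium bromide | C=C(C)[Mg]Br | starting material
7 | (R)-2-methyl-7-(trimethylsilyl)hept-1-en-6-yn-4-ol | C=C(C)C[C@@H](O)CC#C[Si](C)(C)C | intermediate
8 | (S)-2-methyl-7-(trimethylsilyl)hept-6-yne-2,4-diol | CC(C)(O)C[C@@H](O)CC#C[Si](C)(C)C | intermediate
9 | (S)-2-methylhept-6-yne-2,4-diol | CC(C)(O)C[C@@H](O)CC#C | intermediate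
10 | (E)-alkenyldimethylalane of 9 with both oxygens as dimethylaluminium alkoxides | CC(C)(O[Al](C)C)C[C@@H](O[Al](C)C)C/C(C)=C/[Al](C)C | intermediate
11 | (4S,6E)-7-iodo-2,6-dimethylhept-6-ene-2,4-diol | CC(C)(O)C[C@@H](O)C/C(C)=C/I | intermediate
12 | (4S,6E)-2-hydroxy-7-iodo-2,6-dimethylhept-6-en-4-yl methanesulfonate | CC(C)(O)C[C@@H](OS(C)(=O)=O)C/C(C)=C/I | intermediate
13 | (4R)-4-[(2E)-3-iodo-2-methylprop-2-en-1-yl]-2,2-dimethyloxetane (fragment 1) | CC1(C)C[C@H](O1)C/C(C)=C/I | intermediate
14 | (trimethylsilyl)methylmagnesium chloride | C[Si](C)(C)C[Mg]Cl | starting material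
15 | tert-butyl(but-3-yn-1-yloxy)dimethylsilane | C#CCCO[Si](C)(C)C(C)(C)C | starting material
16 | ethylene oxide | C1CO1 | starting material
17 | (trimethylsilyl)methylcopper | C[Si](C)(C)C[Cu] | intermediate
18 | (Z)-{4-(tert-butyldimethylsilyloxy)-2-[(trimethylsilyl)methyl]but-1-en-1-yl}copper | [Cu]/C=C(\C[Si](C)(C)C)CCO[Si](C)(C)C(C)(C)C | intermediate
19 | (Z)-6-(tert-butyldimethylsilyloxy)-4-[(trimethylsilyl)methyl]hex-3-en-1-ol | OCC/C=C(\C[Si](C)(C)C)CCO[Si](C)(C)C(C)(C)C | intermediate
20 | (Z)-tert-butyl({6-iodo-3-[(trimethylsilyl)methyl]hex-3-en-1-yl}oxy)dimethylsilane | ICC/C=C(\C[Si](C)(C)C)CCO[Si](C)(C)C(C)(C)C | intermediate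
21 | methyl but-2-ynoate | CC#CC(=O)OC | starting material
22 | Grignard reagent of 20 | I[Mg]CC/C=C(\C[Si](C)(C)C)CCO[Si](C)(C)C(C)(C)C | intermediate
23 | alkylcopper derived from 22 | [Cu]CC/C=C(\C[Si](C)(C)C)CCO[Si](C)(C)C(C)(C)C | intermediate
24 | 2-cuprio enoate (syn adduct of 23 to 21) | COC(=O)/C([Cu])=C(\C)CC/C=C(\C[Si](C)(C)C)CCO[Si](C)(C)C(C)(C)C | intermediate
25 | methyl (2E,6Z)-9-(tert-butyldimethylsilyloxy)-3-methyl-7-[(trimethylsilyl)methyl]nona-2,6-dienoate | COC(=O)/C=C(\C)CC/C=C(\C[Si](C)(C)C)CCO[Si](C)(C)C(C)(C)C | intermediate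
26 | methyl (2E,6Z)-9-hydroxy-3-methyl-7-[(trimethylsilyl)methyl]nona-2,6-dienoate | COC(=O)/C=C(\C)CC/C=C(\C[Si](C)(C)C)CCO | intermediate
27 | methyl (2E,6Z)-9-iodo-3-methyl-7-[(trimethylsilyl)methyl]nona-2,6-dienoate (fragment 2) | COC(=O)/C=C(\C)CC/C=C(\C[Si](C)(C)C)CCI | intermediate
28 | alkylzinc iodide of 27 | COC(=O)/C=C(\C)CC/C=C(\C[Si](C)(C)C)CC[Zn]I | intermediate
29 | methyl (2E,6Z,10E)-12-[(2R)-4,4-dimethyloxetan-2-yl]-3,11-dimethyl-7-[(trimethylsilyl)methyl]dodeca-2,6,10-trienoate | CC1(C)C[C@H](O1)C/C(C)=C/CC/C(C[Si](C)(C)C)=C/CC/C(C)=C/C(=O)OC | intermediate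
30 | methyl (13E)-2α-(trimethylsilyloxy)labda-8(17),13-dien-15-oate | C=C1CC[C@H]2C(C)(C)C[C@H](O[Si](C)(C)C)C[C@]2(C)[C@H]1CC/C(C)=C/C(=O)OC | intermediate
31 | methyl (13E)-2α-hydroxylabda-8(17),13-dien-15-oate | C=C1CC[C@H]2C(C)(C)C[C@H](O)C[C@]2(C)[C@H]1CC/C(C)=C/C(=O)OC | intermediate
32 | methyl (13E)-2-oxolabda-8(17),13-dien-15-oate | C=C1CC[C@H]2C(C)(C)CC(=O)C[C@]2(C)[C@H]1CC/C(C)=C/C(=O)OC | intermediate
33 | methyl (13E)-2β-hydroxylabda-8(17),13-dien-15-oate | C=C1CC[C@H]2C(C)(C)C[C@@H](O)C[C@]2(C)[C@H]1CC/C(C)=C/C(=O)OC | intermediate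
34 | (13E)-2β-hydroxylabda-8(17),13-dien-15-oic acid | C=C1CC[C@H]2C(C)(C)C[C@@H](O)C[C@]2(C)[C@H]1CC/C(C)=C/C(=O)O | intermediate
35 | acetic (13E)-2β-acetoxylabda-8(17),13-dien-15-oic anhydride | C=C1CC[C@H]2C(C)(C)C[C@@H](OC(C)=O)C[C@]2(C)[C@H]1CC/C(C)=C/C(=O)OC(C)=O | intermediate
36 | (13E)-2β-acetoxylabda-8(17),13-dien-15-oic acid (CNP0255148.2) | C=C1CC[C@H]2C(C)(C)C[C@@H](OC(C)=O)C[C@]2(C)[C@H]1CC/C(C)=C/C(=O)O | target

Total step count: 18
Longest linear sequence: 13 steps (steps 1–7, then 13–18)

Steps most likely to fail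

1. Step 14.
- **What may go wrong:** the unassisted C4 cation may lose a proton, the C2–C3 bond may cleave in a retro-Prins sense, the cascade may stop after ring A, or the two chair foldings may be poorly differentiated.
- **Change of approach:** the oxetane is replaced by a 1,1-disubstituted epoxide, whose opening at C4 can be assisted from the rear by C5. This is the established epoxide-initiated, allylsilane-terminated bicyclization, and the extra oxygen is removed afterwards.
- **Course:** it sets out from 13. B(C6F5)3-catalysed isomerization of the 2,2-disubstituted oxetane gives, with C2–O intact, (4S,6E)-7-iodo-2,6-dimethylhepta-1,6-dien-4-ol F1. TBSCl and imidazole give its tert-butyldimethylsilyl ether F2. mCPBA attacks the 1,1-disubstituted alkene in preference to the iodine-deactivated one and gives the methyloxirane F3, as both C4 epimers, which converge later. Negishi coupling with the zinc reagent 28 under Pd(PPh3)4 gives the epoxy trienyl silane ester F4. MeAlCl2 in CH2Cl2 at −78 °C closes both rings, with the C2 silyloxy group equatorial, to the 4-(hydroxymethyl) bicyclic ester F5. 1,1'-Thiocarbonyldiimidazole gives the imidazole-1-carbothioate F6. Bu3SnH and AIBN in hot toluene (Barton–McCombie deoxygenation) restore the gem-dimethyl group in methyl (13E)-2α-(tert-butyldimethylsilyloxy)labda-8(17),13-dien-15-oate F7. Bu4NF then comes back to the route at 31.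

2. Step 8.
- **What may go wrong:** the silylmethyl group may transfer only sluggishly from copper to the alkyne, and the alkenylcopper may be captured incompletely by the epoxide and merely protonated on work-up.
- **Change of approach:** the fallback avoids carbocupration and fixes the alkene geometry by a ring.
- **Course:** it sets out from 15. Lithiation (n-BuLi) and BF3·OEt2-assisted opening of 16 give 6-(tert-butyldimethylsilyloxy)hex-3-yn-1-ol F8. (Me2HSi)2NH gives the dimethylsilyl ether F9. [Cp*Ru(MeCN)3]PF6 catalyses the intramolecular trans (endo-dig) hydrosilylation to the six-membered cyclic siloxane F10, in which silicon sits on C8 and is necessarily cis to C11. N-Iodosuccinimide in MeCN (iododesilylation with retention) and hydrolytic work-up give (Z)-6-(tert-butyldimethylsilyloxy)-4-iodohex-3-en-1-ol F11. Kumada coupling with excess 14 and Pd(PPh3)4 comes back to the route at 19.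

3. Step 7.
- **What may go wrong:** Grob fragmentation of the γ-mesyloxy alkoxide and base-induced elimination toward the allylic C1 hydrogens compete with the 4-exo-tet closure.
- **Change of approach:** the fallback forms the C4–O bond instead of the C2–O bond, so C2 is inverted beforehand.
- **Course:** it sets out from 7. Mitsunobu inversion (4-nitrobenzoic acid, PPh3, DIAD) gives (S)-2-methyl-7-(trimethylsilyl)hept-1-en-6-yn-4-yl 4-nitrobenzoate F12. K2CO3 in MeOH removes the ester and the alkynyl silyl group to give (S)-2-methylhept-1-en-6-yn-4-ol F13. Methylalumination and iodinolysis as in step 5 give (4S,6E)-7-iodo-2,6-dimethylhepta-1,6-dien-4-ol F1, the compound already met above. A hydrogen-atom-transfer, radical–polar crossover cycloisomerization of this homoallylic alcohol closes the oxetane at the tertiary carbon with C2–O untouched and comes back to the route at 13. Its reagents are [N,N'-bis(3,5-di-tert-butylsalicylidene)ethane-1,2-diaminato]cobalt as catalyst, 1-fluoro-2,4,6-trimethylpyridinium triflate and 1,1,3,3-tetramethyldisiloxane.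

Further compounds
F1 | step 14 | (4S,6E)-7-iodo-2,6-dimethylhepta-1,6-dien-4-ol | C=C(C)C[C@H](O)C/C(C)=C/I
F2 | step 14 | tert-butyldimethylsilyl ether of F1 | C=C(C)C[C@H](O[Si](C)(C)C(C)(C)C)C/C(C)=C/I
F3 | step 14 | methyloxirane from F2 (both C4 epimers) | CC1(CO1)C[C@H](O[Si](C)(C)C(C)(C)C)C/C(C)=C/I
F4 | step 14 | epoxy trienyl silane ester | CC1(CO1)C[C@H](O[Si](C)(C)C(C)(C)C)C/C(C)=C/CC/C(C[Si](C)(C)C)=C/CC/C(C)=C/C(=O)OC
F5 | step 14 | methyl (13E)-2α-(tert-butyldimethylsilyloxy)-4-(hydroxymethyl) bicyclic ester (C4 epimers) | C=C1CC[C@H]2C(C)(CO)C[C@H](O[Si](C)(C)C(C)(C)C)C[C@]2(C)[C@H]1CC/C(C)=C/C(=O)OC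
F6 | step 14 | imidazole-1-carbothioate of F5 | C=C1CC[C@H]2C(C)(COC(=S)n3ccnc3)C[C@H](O[Si](C)(C)C(C)(C)C)C[C@]2(C)[C@H]1CC/C(C)=C/C(=O)OC
F7 | step 14 | methyl (13E)-2α-(tert-butyldimethylsilyloxy)labda-8(17),13-dien-15-oate | C=C1CC[C@H]2C(C)(C)C[C@H](O[Si](C)(C)C(C)(C)C)C[C@]2(C)[C@H]1CC/C(C)=C/C(=O)OC
F8 | step 8 | 6-(tert-butyldimethylsilyloxy)hex-3-yn-1-ol | OCCC#CCCO[Si](C)(C)C(C)(C)C
F9 | step 8 | dimethylsilyl ether of F8 | C[SiH](C)OCCC#CCCO[Si](C)(C)C(C)(C)C
F10 | step 8 | 3-[2-(tert-butyldimethylsilyloxy)ethyl]-2,2-dimethyl-5,6-dihydro-2H-1,2-oxasiline | C[Si]1(C)OCCC=C1CCO[Si](C)(C)C(C)(C)C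
F11 | step 8 | (Z)-6-(tert-butyldimethylsilyloxy)-4-iodohex-3-en-1-ol | OCC/C=C(\I)CCO[Si](C)(C)C(C)(C)C
F12 | step 7 | (S)-2-methyl-7-(trimethylsilyl)hept-1-en-6-yn-4-yl 4-nitrobenzoate | C=C(C)C[C@H](OC(=O)c1ccc(cc1)[N+](=O)[O-])CC#C[Si](C)(C)C
F13 | step 7 | (S)-2-methylhept-1-en-6-yn-4-ol | C=C(C)C[C@H](O)CC#C
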